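All runs stem from a simulated flask for substances that don't exist, and the scatter is random.

The meeting's question was when, within 3.0 h, the flask holds most target and how much, and the evidence on the table was the two earlier runs.

| flask | substrate | partner | remark | time |
|---|---|---|---|---|
| grey | 1 M | 0.74 equiv | run made earlier |  |
| blue | 1 M | 1.7 equiv | run made earlier |  |
| flask | 1.0 M | 1.10 equiv |  | 3.0 h |

| run | time / min | target / % |
|---|---|---|
| grey | 6.00 | 1.5 |
| grey | 12.0 | 4.4 |
| grey | 20.0 | 5.9 |
| grey | 40.0 | 6.6 |
| grey | 60.0 | 4.0 |
| grey | 120 | 0.2 |
| blue | 6.00 | 3.3 |
| blue | 12.0 | 7.9 |
| blue | 20.0 | 11.8 |
| blue | 40.0 | 9.8 |
| blue | 60.0 | 4.9 |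
| blue | 120 | 0 |

(readings scatter by 0.5 percentage points)

- the moment within 3.0 h at which there is most target
- the amount of target, in percent of the substrate charged, at that time

- what is said of target includes crystals
- crystals is a solid; its amount is given per volume of the solution
- the earlier runs were read with a standard deviation of 0.5 percentage points
- steps that have been proposed: partner + intermediate -> target; crystals <-> target; intermediate -> decomposed reagent; target -> over-reaction product; substrate -> intermediate

The first speaker noted that target rose and fell in both runs, the grey reading being down to 0.2 % at 120 min, so the meeting looked for an early peak rather than the end of the time allowed. I, as secretary, then argued in logarithms: between the highest readings, 6.6 % in grey and 11.8 % in blue, the ratio of common logarithms came to 0.699, and I called this number, the rise in the logarithm of the highest target per unit rise in the logarithm of the [partner] charged at fixed [substrate], the peak order, an apparent order read off two scattered readings. For the flask, the logarithm of the partner ratio against grey is 0.172, which the peak order turns into 0.120, so ten to that power multiplies the grey reading by 1.32, giving 8.71 %, while the same line drawn through the times of those two readings gave me 0.479 h. The forecaster tabled 8.9 % at 0.48 h, slightly higher than my peak, on the ground that “Interpolating on log partner, 1.10 equiv should peak near 9% at about 28 min”.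

The flask gives 9.04 % at 0.448 h, so the forecast stands within its margins; crystals are at 0 % at that moment, and how little target dissolves changes neither number. Put on the grey run's highest value without scatter, 6.90 %, the peak order's multiplier gives 9.11 %.

    partner + intermediate → target (k = 0.0495 /M/min)
    crystals ⇌ target, rate k2*(cs2 - [target]) while solid is left; crystals form when [target] > cs2 (solubility = 0.760 M, k = 12.8 /min)
    intermediate → decomposed reagent (k = 0.0240 /min)
    target → over-reaction product (k = 0.112 /min)
    substrate → intermediate (k = 0.0367 /min)

For the same flask with 0.440 equiv of partner, less than in grey, the peak order applied to the grey reading gives 4.59 %. The computed best of that flask is 4.59 %.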